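Retrosynthetic overview
1. Lukianol A ⇒ its tris(methyl ether); the three aryl O–CH3 bonds are cleaved last.
2. Key disconnection: the acyl C–O bond of the oxazinone, formed by the enol oxygen of an N-phenacyl ketone attacking a pyrrole-2-carboxyl. A second, equivalent carboxyl is added back at C6 ⇒ a symmetric N-phenacyl-3,4-diarylpyrrole-2,5-dicarboxylic acid.
3. Both pyrrole C–N bonds (Paal–Knorr) ⇒ 2-amino-4'-methoxyacetophenone plus a 3,4-diaryl-2,5-dioxohexanedioic acid, which is the oxidative dimer of 4-methoxyphenylpyruvic acid.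
4. Ring order: pyrrole first (step 1), 1,4-oxazin-2-one ring second (step 2), deprotection third.

Assumption: the target (lukianol A) is achiral, with no stereocentre and no resolvable axis. No enantiomer has to be selected, and the compound is made exactly as drawn in the SMILES.

Step 1
Reactants: 1 3-(4-methoxyphenyl)-2-oxopropanoic acid (2 equiv); 2 2-amino-1-(4-methoxyphenyl)ethan-1-one hydrochloride (1 equiv)
Product: 4 1-[2-(4-methoxyphenyl)-2-oxoethyl]-3,4-bis(4-methoxyphenyl)-1H-pyrrole-2,5-dicarboxylic acid, via diketo diacid 3 (not isolated)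
Conditions: n-BuLi (4 equiv), THF, −78 °C; I2 (1 equiv), −78 °C → rt; then 2, NaOAc (1.2 equiv), AcOH, 4 Å MS, rt → 45 °C, 16 h; aq HCl work-up
Reagents that add atoms: none
Why: Double deprotonation of the largely enolic keto acid and I2 oxidation couple two units at the benzylic carbon (oxidative enolate homocoupling) to the 1,4-diketone 3; its very electrophilic α-keto-acid carbonyls capture the amine, released slowly by the acetate buffer, faster than the deactivated p-anisoyl ketone of 2 can self-condense, and Paal–Knorr cyclodehydration forms both C–N bonds, while the two stereocentres of 3 vanish on aromatisation.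

Step 2
Reactants: 4 1-[2-(4-methoxyphenyl)-2-oxoethyl]-3,4-bis(4-methoxyphenyl)-1H-pyrrole-2,5-dicarboxylic acid
Product: 7 3,7,8-tris(4-methoxyphenyl)-1H-pyrrolo[2,1-c][1,4]oxazin-1-one (lukianol A trimethyl ether), via mixed anhydride 5 (not isolated), via lactone acid 6 (not isolated)
Conditions: AgOAc (10 mol %), KOAc (30 mol %), Ac2O (1.5 equiv), NMP, Ar, dark, 90 °C, 1 h, then 125 °C, 14 h
Reagents that add atoms: none
Why: Proposed new method: a one-flask, silver-catalysed desymmetrising enol-lactonisation/protodecarboxylation of a pyrrole-2,5-dicarboxylic acid, in which Ac2O turns one of the two equivalent carboxyls into mixed anhydride 5, acetate enolises the N-CH2-C(=O)Ar ketone, and the enolate oxygen closes the six-membered ring by 6-exo-trig O-acylation (C-acylation would need a four-membered ring) to give 6; the remaining carboxyl stays available through acetate/anhydride exchange and forms a carboxylate of monovalent silver that is twisted out of plane by its two flanking substituents and activated by the new lactone acceptor, so it extrudes CO2 to a 2-pyrrolylsilver species that the AcOH released in the ring closure protonates, regenerating AgOAc; loss of one CO2 before ring closure leads to the same product, and only double decarboxylation is unproductive, which the 90 °C hold suppresses; the closest known reaction types are Ac2O/acetate enol lactonisation of keto acids and AgOAc-catalysed protodecarboxylation of heteroaromatic acids in NMP, which have not been merged or run in the presence of an anhydride.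

Step 3
Reactants: 7 3,7,8-tris(4-methoxyphenyl)-1H-pyrrolo[2,1-c][1,4]oxazin-1-one
Product: 8 3,7,8-tris(4-hydroxyphenyl)-1H-pyrrolo[2,1-c][1,4]oxazin-1-one (lukianol A)
Conditions: BBr3 (6 equiv), CH2Cl2, −78 °C → rt, 12 h; ice-water quench
Reagents that add atoms: none
Why: In this Lewis-acid aryl methyl ether cleavage, BBr3 binds each anisyl oxygen and bromide removes the methyl group by SN2, whereas the lactone has only sp2 C–O bonds and a donor-deactivated pyrrole-2-carbonyl, so it survives the reagent and the cold aqueous quench; no stereocentre is involved.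

Compound list
1 | 3-(4-methoxyphenyl)-2-oxopropanoic acid (4-methoxyphenylpyruvic acid) | COc1ccc(CC(=O)C(=O)O)cc1 | starting material
2 | 2-amino-1-(4-methoxyphenyl)ethan-1-one hydrochloride | COc1ccc(cc1)C(=O)CN.Cl | starting material
3 | 3,4-bis(4-methoxyphenyl)-2,5-dioxohexanedioic acid (dl/meso mixture, present in the flask as its dilithium salt; both stereocentres are erased in the same step) | COc1ccc(cc1)C(C(=O)C(=O)O)C(C(=O)C(=O)O)c1ccc(OC)cc1 | intermediate
4 | 1-[2-(4-methoxyphenyl)-2-oxoethyl]-3,4-bis(4-methoxyphenyl)-1H-pyrrole-2,5-dicarboxylic acid | COc1ccc(cc1)C(=O)Cn1c(C(=O)O)c(-c2ccc(OC)cc2)c(-c2ccc(OC)cc2)c1C(=O)O | intermediate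
5 | mono(acetic) mixed anhydride of 4 | COc1ccc(cc1)C(=O)Cn1c(C(=O)OC(C)=O)c(-c2ccc(OC)cc2)c(-c2ccc(OC)cc2)c1C(=O)O | intermediate
6 | 3,7,8-tris(4-methoxyphenyl)-1-oxo-1H-pyrrolo[2,1-c][1,4]oxazine-6-carboxylic acid | COc1ccc(cc1)-c1cn2c(C(=O)O)c(-c3ccc(OC)cc3)c(-c3ccc(OC)cc3)c2c(=O)o1 | intermediate
7 | 3,7,8-tris(4-methoxyphenyl)-1H-pyrrolo[2,1-c][1,4]oxazin-1-one (lukianol A trimethyl ether) | COc1ccc(cc1)-c1cn2cc(-c3ccc(OC)cc3)c(-c3ccc(OC)cc3)c2c(=O)o1 | intermediate
8 | 3,7,8-tris(4-hydroxyphenyl)-1H-pyrrolo[2,1-c][1,4]oxazin-1-one (lukianol A, achiral) | O=c1oc(-c2ccc(O)cc2)cn2cc(-c3ccc(O)cc3)c(-c3ccc(O)cc3)c12 | target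

Total step count: 3 (isolated products 4, 7 and 8). Longest linear sequence: 3.

Steps most likely to fail

Step 2 (the proposed new cascade).
- Risks: the silver carboxylate of the hindered acid 6 may not lose CO2 while anhydride is present, or both carboxyls of 4 may be lost before the ring closes.
- Fallback (known chemistry only), from 4 back to 7: the ring closure and the carboxyl removal are separated, and metal-carboxylate extrusion is given up for electrophilic ipso-substitution.
- Compound 4 is closed by the classical enol lactonisation (Ac2O, NaOAc, reflux), which runs through 5, and lactone acid 6 is isolated.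
- The carboxyl of 6 is exchanged for iodine by the classical iodinative decarboxylation of pyrrole α-acids (I2, KI, NaHCO3, ClCH2CH2Cl–H2O, 75 °C). This gives 6-iodo-3,7,8-tris(4-methoxyphenyl)-1H-pyrrolo[2,1-c][1,4]oxazin-1-one F1.
- The C–I bond of F1 is reduced by transfer hydrodehalogenation (Pd(PPh3)4 cat., HCO2Na, DMF, 80 °C), which spares the enol double bond and delivers 7.

Step 1 (oxidative dimerisation/Paal–Knorr with an α-aminoketone).
- Risks: free 2 may self-condense to the dihydropyrazine, and 3 may cyclise to the furan before the amine arrives.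
- Fallback, from 1 back to 4: no free aminoketone is used. The N-substituent is attached by SN2 alkylation after the pyrrole exists.
- Compound 1 is dimerised to 3 as in step 1, and the flask is charged with NH4OAc instead of 2. This gives 3,4-bis(4-methoxyphenyl)-1H-pyrrole-2,5-dicarboxylic acid F2.
- TMSCHN2 in MeOH–toluene at 0 °C converts F2 into dimethyl 3,4-bis(4-methoxyphenyl)-1H-pyrrole-2,5-dicarboxylate F3.
- N-alkylation with commercial 2-bromo-1-(4-methoxyphenyl)ethan-1-one (COc1ccc(cc1)C(=O)CBr), K2CO3, acetone, reflux gives dimethyl 1-[2-(4-methoxyphenyl)-2-oxoethyl]-3,4-bis(4-methoxyphenyl)-1H-pyrrole-2,5-dicarboxylate F4.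
- Saponification (KOH, aq EtOH–THF, 60 °C, then HCl) returns 4.

Step 3 (triple demethylation next to the enol lactone).
- Risks: incomplete cleavage, or opening of the lactone during reaction or quench.
- Fallback, from 4 to 8: the methyl ethers are removed before the lactone exists, and the phenols are carried through ring closure as acetates.
- BBr3 (CH2Cl2, −78 °C → rt) on 4 gives 1-[2-(4-hydroxyphenyl)-2-oxoethyl]-3,4-bis(4-hydroxyphenyl)-1H-pyrrole-2,5-dicarboxylic acid F5.
- The conditions of step 2 with 5 equiv of Ac2O acetylate the phenols and close the ring to 3,7,8-tris(4-acetoxyphenyl)-1-oxo-1H-pyrrolo[2,1-c][1,4]oxazine-6-carboxylic acid F6, which is not isolated.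
- F6 loses CO2 in the same flask to give 3,7,8-tris(4-acetoxyphenyl)-1H-pyrrolo[2,1-c][1,4]oxazin-1-one (lukianol A triacetate) F7.
- Near-neutral selective cleavage of the aryl acetates (NH4OAc, MeOH–H2O, rt) leaves the less electrophilic pyrrole-2-carbonyl lactone intact and gives 8.

Further compounds
F1 | step 2 | 6-iodo-3,7,8-tris(4-methoxyphenyl)-1H-pyrrolo[2,1-c][1,4]oxazin-1-one | COc1ccc(cc1)-c1cn2c(I)c(-c3ccc(OC)cc3)c(-c3ccc(OC)cc3)c2c(=O)o1
F2 | step 1 | 3,4-bis(4-methoxyphenyl)-1H-pyrrole-2,5-dicarboxylic acid | OC(=O)c1[nH]c(C(=O)O)c(-c2ccc(OC)cc2)c1-c1ccc(OC)cc1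
F3 | step 1 | dimethyl 3,4-bis(4-methoxyphenyl)-1H-pyrrole-2,5-dicarboxylate | COC(=O)c1[nH]c(C(=O)OC)c(-c2ccc(OC)cc2)c1-c1ccc(OC)cc1
F4 | step 1 | dimethyl 1-[2-(4-methoxyphenyl)-2-oxoethyl]-3,4-bis(4-methoxyphenyl)-1H-pyrrole-2,5-dicarboxylate | COC(=O)c1c(-c2ccc(OC)cc2)c(-c2ccc(OC)cc2)c(C(=O)OC)n1CC(=O)c1ccc(OC)cc1
F5 | step 3 | 1-[2-(4-hydroxyphenyl)-2-oxoethyl]-3,4-bis(4-hydroxyphenyl)-1H-pyrrole-2,5-dicarboxylic acid | Oc1ccc(cc1)C(=O)Cn1c(C(=O)O)c(-c2ccc(O)cc2)c(-c2ccc(O)cc2)c1C(=O)O
F6 | step 3 | 3,7,8-tris(4-acetoxyphenyl)-1-oxo-1H-pyrrolo[2,1-c][1,4]oxazine-6-carboxylic acid | CC(=O)Oc1ccc(cc1)-c1cn2c(C(=O)O)c(-c3ccc(OC(C)=O)cc3)c(-c3ccc(OC(C)=O)cc3)c2c(=O)o1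
F7 | step 3 | 3,7,8-tris(4-acetoxyphenyl)-1H-pyrrolo[2,1-c][1,4]oxazin-1-one (lukianol A triacetate) | CC(=O)Oc1ccc(cc1)-c1cn2cc(-c3ccc(OC(C)=O)cc3)c(-c3ccc(OC(C)=O)cc3)c2c(=O)o1
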